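## Retrosynthetic overview

- Target numbering (cyclohex-3-en-1-yl): C-1 ester carbon, C-4 methyl-bearing olefinic carbon, C-5 CH–CH2OAr, C-6 CMe2. The ester C–O bond and the C-3=C-4 double bond are traced back together to an oxygen bridge, i.e. to a 7-oxabicyclo[2.2.1]heptane that is opened last by acylative ether cleavage. The aryl ether comes from a Mitsunobu reaction with umbelliferone.
- Enabling feature: C-1 (O-bearing) and C-4 (methyl-bearing) sit 1,4 across the cyclohexene ring, and the ester oxygen is cis to the CH2OAr group. An oxygen bridge C-1–O–C-4 therefore turns C-4, C-3, C-2, C-1 and that oxygen into 2-methylfuran, and C-5/C-6 into a two-carbon dienophile whose CH2O carbon must be exo.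
- Key disconnection: bonds C-4–C-5 and C-1–C-6, made in one Diels–Alder reaction of 2-methylfuran with methyl 3-bromopropiolate. The dienophile is at the alkyne oxidation level, and the bromine is the place-holder for the geminal methyl groups, which a double cuprate addition puts in.
- Stereocontrol: bridgeheads from the cycloaddition, exo C-5 substituent by equilibration, absolute configuration by separation of diastereomeric (S)-1-phenylethyl esters.
- Ring order: the carbocycle is the only ring built (step 2, as an oxygen-bridged bicycle); the coumarin is bought intact; the temporary oxygen-bridged ring is opened in step 9.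

Key step: step 2

Remark: compounds 4 to 10 are racemic; their names and SMILES show the enantiomer that is carried on after the separation in step 6.

## Route

Step 1
Reactants: 1 methyl propiolate
Product: 2 methyl 3-bromoprop-2-ynoate
Conditions: NBS, AgNO3 (10 mol %), acetone, rt
Reagents that add atoms: N-bromosuccinimide, O=C1CCC(=O)N1Br
Why: Silver-catalysed electrophilic bromination of the terminal alkyne C–H (through the silver acetylide) is the standard preparation of 1-bromoalkynes and leaves the ester untouched; no stereocenter is formed.

Step 2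
Reactants: 2 methyl 3-bromoprop-2-ynoate; 3 2-methylfuran
Product: 4 rac-methyl (1S,4R)-3-bromo-1-methyl-7-oxabicyclo[2.2.1]hepta-2,5-diene-2-carboxylate
Conditions: 3 (4 equiv), toluene, 80 °C, 24 h, sealed vessel
Reagents that add atoms: none
Why: Thermal Diels–Alder reaction in which the furan (C-2 to C-5) adds as the 4π component across the electron-poor triple bond in a concerted, asynchronous [4+2] cycloaddition; the closest known reaction type is the cycloaddition of 2-alkylfurans with 3-halopropiolates. The six-membered carbocycle is closed in the suprafacial [π4s+π2s] mode, both new C–C bonds forming on one face of the furan, which at the same time creates the oxygen-bridged bicyclo[2.2.1] framework. The two bridgehead stereocenters arise together and their relative configuration is dictated by the bicycle (the oxygen bridge can only be cis), so one racemic diastereomer should result; the absolute configuration is selected in step 6. The selectivity needed is regioselectivity (ester-bearing carbon next to the methyl-bearing bridgehead), secured by the match of the largest HOMO coefficient of 2-methylfuran at its unsubstituted C-5 with the largest LUMO coefficient at the bromine-bearing β-carbon of the ynoate. The bromine both activates the dienophile and holds the place of the geminal methyl groups, and neutral conditions below 90 °C should avoid cycloreversion and acid-induced aromatisation of the adduct.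

Step 3
Reactants: 4 rac-methyl (1S,4R)-3-bromo-1-methyl-7-oxabicyclo[2.2.1]hepta-2,5-diene-2-carboxylate
Product: 7 rac-methyl (1S,2S,4R)-1,3,3-trimethyl-7-oxabicyclo[2.2.1]hept-5-ene-2-carboxylate, via dimethyl diene ester 5 (not isolated), via silyl ketene acetal 6 (not isolated)
Conditions: Me2CuLi (3 equiv, from CuI and MeLi), Me3SiCl (2 equiv), Et2O/THF, −78 to −30 °C; then aq NH4Cl
Reagents that add atoms: lithium dimethylcuprate, [Li+].C[Cu-]C
Why: Addition–elimination of the cuprate at the bromine-bearing β-carbon (a vinylogous acyl bromide) gives 5, and a second, Me3SiCl-accelerated conjugate addition to the strained bicyclic enoate builds the quaternary carbon and is trapped as silyl ketene acetal 6 before the ester enolate can expel the bridging oxygen; hydrolytic protonation from the exo face should give mainly the endo ester, a provisional configuration at C-2 that step 5 corrects.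

Step 4
Reactants: 7 rac-methyl (1S,2S,4R)-1,3,3-trimethyl-7-oxabicyclo[2.2.1]hept-5-ene-2-carboxylate
Product: 8 rac-methyl (1S,2S,4R)-1,3,3-trimethyl-7-oxabicyclo[2.2.1]heptane-2-carboxylate
Conditions: H2 (1 atm), 5% Pd/C, EtOAc, rt
Reagents that add atoms: none
Why: Heterogeneous catalytic hydrogenation of the strained, unhindered disubstituted alkene is fast and chemoselective (ester and bridging ether are inert) and removes the allylic C–O activation, so that the later ionisation gives a simple tertiary cation; no new stereocenter is formed.

Step 5
Reactants: 8 rac-methyl (1S,2S,4R)-1,3,3-trimethyl-7-oxabicyclo[2.2.1]heptane-2-carboxylate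
Product: 10 rac-(1S,2R,4R)-1,3,3-trimethyl-7-oxabicyclo[2.2.1]heptane-2-carboxylic acid, via exo methyl ester 9 (not isolated)
Conditions: NaOMe (0.3 equiv), MeOH, 65 °C; then KOH, H2O, reflux; then aq HCl, recrystallisation
Reagents that add atoms: potassium hydroxide, [K+].[OH-]
Why: Base-mediated epimerisation through the ester enolate (reprotonation by methanol being faster than β-elimination of the bridge oxygen) should drive C-2 to the thermodynamically favoured exo configuration, in which the substituent is syn to the oxygen bridge and avoids the endo hydrogens at C-5 and C-6, and the less hindered exo ester is then saponified, which sets the cis relation between the future ester oxygen and the future CH2OAr group.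

Step 6
Reactants: 10 rac-(1S,2R,4R)-1,3,3-trimethyl-7-oxabicyclo[2.2.1]heptane-2-carboxylic acid; 11 (S)-1-phenylethanol
Product: 12 (1S)-1-phenylethyl (1S,2R,4R)-1,3,3-trimethyl-7-oxabicyclo[2.2.1]heptane-2-carboxylate
Conditions: DCC, DMAP (10 mol %), CH2Cl2, 0 °C to rt; chromatography, then crystallisation
Reagents that add atoms: none
Why: Steglich esterification with an enantiopure alcohol converts the two enantiomers of the racemic acid into two diastereomeric esters, 12 and the ester of the (1R,2S,4S) acid, which should be separable by chromatography and crystallisation; only 12 (at best half of the material) is carried on, and its assignment would be confirmed by X-ray analysis against the known (S) center of the auxiliary, which fixes the absolute configuration of all ring stereocenters.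

Step 7
Reactants: 12 (1S)-1-phenylethyl (1S,2R,4R)-1,3,3-trimethyl-7-oxabicyclo[2.2.1]heptane-2-carboxylate
Product: 13 [(1S,2S,4R)-1,3,3-trimethyl-7-oxabicyclo[2.2.1]heptan-2-yl]methanol
Conditions: LiAlH4, THF, 0 °C to rt
Reagents that add atoms: none
Why: Hydride reduction of the ester with LiAlH4 gives the primary alcohol and returns the auxiliary alcohol, while the bridging ether and all stereocenters (none is epimerisable once the carbonyl is gone) stay untouched.

Step 8
Reactants: 13 [(1S,2S,4R)-1,3,3-trimethyl-7-oxabicyclo[2.2.1]heptan-2-yl]methanol; 14 umbelliferone (7-hydroxy-2H-chromen-2-one)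
Product: 15 7-{[(1S,2S,4R)-1,3,3-trimethyl-7-oxabicyclo[2.2.1]heptan-2-yl]methoxy}-2H-chromen-2-one
Conditions: PPh3, DIAD, THF/toluene, 0 to 60 °C
Reagents that add atoms: none
Why: Mitsunobu etherification, in which the acidic phenol (pKa about 8) displaces the oxyphosphonium-activated primary carbinol by SN2 attack at the CH2 carbon, so that no stereocenter is involved and the lactone of the coumarin survives the neutral conditions.

Step 9
Reactants: 15 7-{[(1S,2S,4R)-1,3,3-trimethyl-7-oxabicyclo[2.2.1]heptan-2-yl]methoxy}-2H-chromen-2-one; 16 3-methylbutanoic anhydride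
Product: 18 (1R,5S)-4,6,6-trimethyl-5-{[(2-oxo-2H-chromen-7-yl)oxy]methyl}cyclohex-3-en-1-yl 3-methylbutanoate, via tertiary carbocation 17 (not isolated)
Conditions: 16 (2.5 equiv), FeCl3 (5 mol %), CH2Cl2, −20 to 0 °C
Reagents that add atoms: none
Why: Lewis-acid-catalysed acylative cleavage of the bridged ether, in which acylation of the ether oxygen gives an acyloxonium ion that ionises at the tertiary, methyl-bearing carbon to cation 17, leaving the isovalerate on the secondary carbon with retention, and loss of a proton from the ring CH2 (rather than from the hindered methine or the methyl group) should give the trisubstituted alkene, as in the acetolysis of cineole-type ethers; both stereocenters are carried over unchanged.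

## Compound list

1 | methyl propiolate (methyl prop-2-ynoate) | C#CC(=O)OC | starting material
2 | methyl 3-bromoprop-2-ynoate | BrC#CC(=O)OC | intermediate
3 | 2-methylfuran | Cc1ccco1 | starting material
4 | rac-methyl (1S,4R)-3-bromo-1-methyl-7-oxabicyclo[2.2.1]hepta-2,5-diene-2-carboxylate | C[C@@]12C=C[C@@H](O1)C(Br)=C2C(=O)OC | intermediate
5 | rac-methyl (1S,4R)-1,3-dimethyl-7-oxabicyclo[2.2.1]hepta-2,5-diene-2-carboxylate | C[C@@]12C=C[C@@H](O1)C(C)=C2C(=O)OC | intermediate
6 | rac-{methoxy[(1S,4R)-1,3,3-trimethyl-7-oxabicyclo[2.2.1]hept-5-en-2-ylidene]methoxy}trimethylsilane (silyl ketene acetal, double-bond geometry not defined) | C[C@@]12C=C[C@@H](O1)C(C)(C)C2=C(OC)O[Si](C)(C)C | intermediate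
7 | rac-methyl (1S,2S,4R)-1,3,3-trimethyl-7-oxabicyclo[2.2.1]hept-5-ene-2-carboxylate (ester endo) | C[C@@]12C=C[C@@H](O1)C(C)(C)[C@@H]2C(=O)OC | intermediate
8 | rac-methyl (1S,2S,4R)-1,3,3-trimethyl-7-oxabicyclo[2.2.1]heptane-2-carboxylate (ester endo) | C[C@@]12CC[C@@H](O1)C(C)(C)[C@@H]2C(=O)OC | intermediate
9 | rac-methyl (1S,2R,4R)-1,3,3-trimethyl-7-oxabicyclo[2.2.1]heptane-2-carboxylate (ester exo) | C[C@@]12CC[C@@H](O1)C(C)(C)[C@H]2C(=O)OC | intermediate
10 | rac-(1S,2R,4R)-1,3,3-trimethyl-7-oxabicyclo[2.2.1]heptane-2-carboxylic acid (carboxyl exo) | C[C@@]12CC[C@@H](O1)C(C)(C)[C@H]2C(=O)O | intermediate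
11 | (S)-1-phenylethanol | C[C@H](O)c1ccccc1 | starting material
12 | (1S)-1-phenylethyl (1S,2R,4R)-1,3,3-trimethyl-7-oxabicyclo[2.2.1]heptane-2-carboxylate | C[C@@]12CC[C@@H](O1)C(C)(C)[C@H]2C(=O)O[C@@H](C)c1ccccc1 | intermediate
13 | [(1S,2S,4R)-1,3,3-trimethyl-7-oxabicyclo[2.2.1]heptan-2-yl]methanol (CH2OH exo) | C[C@@]12CC[C@@H](O1)C(C)(C)[C@H]2CO | intermediate
14 | umbelliferone (7-hydroxy-2H-chromen-2-one) | Oc1ccc2ccc(=O)oc2c1 | starting material
15 | 7-{[(1S,2S,4R)-1,3,3-trimethyl-7-oxabicyclo[2.2.1]heptan-2-yl]methoxy}-2H-chromen-2-one | C[C@@]12CC[C@@H](O1)C(C)(C)[C@H]2COc1ccc2ccc(=O)oc2c1 | intermediate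
16 | 3-methylbutanoic anhydride (isovaleric anhydride) | CC(C)CC(=O)OC(=O)CC(C)C | starting material
17 | tertiary carbocation at C-4 of the ring-opened isovalerate (C-1 R, C-5 S as in the target) | C[C+]1CC[C@@H](OC(=O)CC(C)C)C(C)(C)[C@H]1COc1ccc2ccc(=O)oc2c1 | intermediate
18 | (1R,5S)-4,6,6-trimethyl-5-{[(2-oxo-2H-chromen-7-yl)oxy]methyl}cyclohex-3-en-1-yl 3-methylbutanoate | CC1=CC[C@@H](OC(=O)CC(C)C)C(C)(C)[C@H]1COc1ccc2ccc(=O)oc2c1 | target

## Step count and risks

Total step count: 9. Longest linear sequence: 9 steps (1 to 18).

Steps most likely to fail: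

1. Step 9. What may go wrong: loss of regiocontrol when the tertiary cation sheds a proton (exocyclic or tetrasubstituted double-bond isomers), capture of the cation by carboxylate, or acid-induced migration of the new double bond. Fallback, from 15 back to 18: the three events are separated. The bridge is opened with Me2BBr (CH2Cl2, −78 °C, then aq NaHCO3), which attacks the tertiary carbon in an SN1-like way, to give 7-{[(1S,5R)-2-bromo-5-hydroxy-2,6,6-trimethylcyclohexyl]methoxy}-2H-chromen-2-one F1. Dehydrobromination with DBU (toluene, 80 °C), which should take the accessible ring CH2 proton anti to bromine, gives the homoallylic alcohol 7-{[(1S,5R)-5-hydroxy-2,6,6-trimethylcyclohex-2-en-1-yl]methoxy}-2H-chromen-2-one F2. Acylation with 3-methylbutanoyl chloride (pyridine, DMAP, CH2Cl2) then gives 18.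

2. Step 3. What may go wrong: incomplete second conjugate addition at the fully substituted β-carbon, or expulsion of the bridging oxygen from the ester enolate before it is silylated. Fallback, from 3 back to 8: the geminal methyl groups are carried into the cycloaddition as a spirocyclopropane. Methyl 2-cyclopropylideneacetate F3 is made by Wittig olefination of 1-ethoxy-1-(trimethylsilyloxy)cyclopropane with methyl (triphenylphosphoranylidene)acetate (cat. PhCO2H, toluene, 90 °C). This strain-activated dienophile is added to 3 (neat, about 10 kbar, rt) to give the spiro adduct rac-methyl (1'S,4'R)-1'-methylspiro[cyclopropane-1,3'-[7]oxabicyclo[2.2.1]hept[5]ene]-2'-carboxylate F4. Hydrogenation over PtO2 in AcOH saturates the double bond and cleaves the distal CH2–CH2 bond of the cyclopropane, giving 8 together with its C-2 epimer 9, which step 5 equilibrates.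

3. Step 5. What may go wrong: incomplete or unfavourable endo-to-exo equilibration, or opening of the oxygen bridge by β-elimination from the ester enolate in hot alkoxide. Fallback, from 8 back to 10: the epimerisation is moved to the aldehyde oxidation level, where enolisation needs far milder base. Reduction with i-Bu2AlH (toluene, −78 °C) gives rac-(1S,2S,4R)-1,3,3-trimethyl-7-oxabicyclo[2.2.1]heptane-2-carbaldehyde F5. Equilibration with DBU (CH2Cl2, rt) gives the exo aldehyde rac-(1S,2R,4R)-1,3,3-trimethyl-7-oxabicyclo[2.2.1]heptane-2-carbaldehyde F6. Pinnick oxidation (NaClO2, NaH2PO4, 2-methylbut-2-ene, t-BuOH/H2O) then gives 10.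

Further compounds
F1 | step 9 | 7-{[(1S,5R)-2-bromo-5-hydroxy-2,6,6-trimethylcyclohexyl]methoxy}-2H-chromen-2-one (both epimers at the bromine-bearing carbon) | CC1(Br)CC[C@@H](O)C(C)(C)[C@H]1COc1ccc2ccc(=O)oc2c1
F2 | step 9 | 7-{[(1S,5R)-5-hydroxy-2,6,6-trimethylcyclohex-2-en-1-yl]methoxy}-2H-chromen-2-one | CC1=CC[C@@H](O)C(C)(C)[C@H]1COc1ccc2ccc(=O)oc2c1
F3 | step 3 | methyl 2-cyclopropylideneacetate | COC(=O)C=C1CC1
F4 | step 3 | rac-methyl (1'S,4'R)-1'-methylspiro[cyclopropane-1,3'-[7]oxabicyclo[2.2.1]hept[5]ene]-2'-carboxylate (both epimers at C-2') | C[C@@]12C=C[C@@H](O1)C3(CC3)C2C(=O)OC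
F5 | step 5 | rac-(1S,2S,4R)-1,3,3-trimethyl-7-oxabicyclo[2.2.1]heptane-2-carbaldehyde (formyl endo) | C[C@@]12CC[C@@H](O1)C(C)(C)[C@@H]2C=O
F6 | step 5 | rac-(1S,2R,4R)-1,3,3-trimethyl-7-oxabicyclo[2.2.1]heptane-2-carbaldehyde (formyl exo) | C[C@@]12CC[C@@H](O1)C(C)(C)[C@H]2C=O
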